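**Retrosynthetic overview**

- The strategy rests on the C4–C5 bond of the carbocycle (C1 = CH bearing isopropenyl, C2H=C3(CH3), C4 = CH bearing C7H2OAr, C5 = quaternary C with CH3 and CH2CH2CO2H, C6H2). This bond joins an allylic CH to a quaternary carbon, as in the first ring closure of a terpenoid chain.
- Late disconnections: the C7–O aryl ether (Mitsunobu reaction with umbelliferone) and the isopropenyl group (from a C1 thioester via the methyl ketone and methylenation).
- Key disconnection: C4–C5, by proton-initiated cation–olefin cyclisation of an acyclic (R)-configured 1,5-diene (E C5=C6 alkene, Z C3=C4 allylic acetate).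
- The diene comes from an oxazolidinone-controlled alkylation (C1–C2 bond) of an E β,γ-unsaturated imide (aldol, then Johnson–Claisen) with a Z allylic bromide from citraconic anhydride.
- Ring order: only the cyclohexene is built (key step); the coumarin arrives intact with umbelliferone.

Key step: step 10

Remark: the cyclisation precursor has two C=C bonds (a 1,5-diene, not a triene). Its C1 carboxyl is carried as an S-ethyl thioester and the chain acid as a methyl ester, so that the C1 acyl group can later be converted selectively. The ring numbering C1–C7 of the overview is used in all explanations; in the systematic names of the cyclic compounds the ring is numbered from the quaternary carbon, so overview C5, C4 and C1 are C1, C2 and C5 of those names.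

**Route**

Step 1
Reactants: 1 tert-butyl acetate; 2 methacrolein
Product: 4 tert-butyl 3-hydroxy-4-methylpent-4-enoate (racemic), via lithium enolate 3 (not isolated)
Conditions: LDA, THF, −78 °C; then 2; aqueous NH4Cl
Reagents that add atoms: none
Why: Aldol addition of a lithium ester enolate to the aldehyde carbonyl of methacrolein is 1,2-selective at −78 °C, and the racemic carbinol centre does not matter because it is erased in step 2.

Step 2
Reactants: 4 tert-butyl 3-hydroxy-4-methylpent-4-enoate; 5 trimethyl orthoacetate
Product: 7 1-tert-butyl 7-methyl (E)-4-methylhept-3-enedioate, via mixed ketene acetal 6 (not isolated)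
Conditions: 5 (excess), catalytic EtCO2H, toluene, 110 °C, MeOH distilled off
Reagents that add atoms: none
Why: Johnson–Claisen rearrangement, in which the chair [3,3] transition state of the mixed ketene acetal places the CH2CO2tBu group equatorial and so should give the E trisubstituted C5=C6 alkene together with the two-carbon ester chain.

Step 3
Reactants: 7 1-tert-butyl 7-methyl (E)-4-methylhept-3-enedioate
Product: 9 (E)-7-methoxy-4-methyl-7-oxohept-3-enoic acid, via trimethylsilyl ester 8 (not isolated)
Conditions: TMSOTf, 2,6-lutidine, CH2Cl2, 0 °C to rt; then water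
Reagents that add atoms: none
Why: Silyl triflate-mediated tert-butyl ester cleavage (loss of isobutene to the silyl ester, hydrolysed on work-up) is selective over the methyl ester and avoids protic acid that could lactonise the β,γ-unsaturated acid.

Step 4
Reactants: 9 (E)-7-methoxy-4-methyl-7-oxohept-3-enoic acid; 10 (R)-4-benzyloxazolidin-2-one
Product: 12 (R)-4-benzyl-3-[(E)-7-methoxy-4-methyl-7-oxohept-3-enoyl]oxazolidin-2-one, via mixed pivalic anhydride 11 (not isolated)
Conditions: PivCl, Et3N, THF, −20 °C; then LiCl, 10, −20 °C to rt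
Reagents that add atoms: none
Why: N-acylation of the oxazolidinone through a mixed pivalic anhydride under the mild Et3N/LiCl protocol is standard and should keep the alkene out of conjugation.

Step 5
Reactants: 13 citraconic anhydride
Product: 14 (Z)-2-methylbut-2-ene-1,4-diol
Conditions: LiAlH4, Et2O, 0 °C to rt; aqueous NaOH work-up
Reagents that add atoms: none
Why: Hydride reduction of the cyclic anhydride gives the diol, and the ring of the starting material fixes the Z geometry that becomes the C3=C4 alkene.

Step 6
Reactants: 14 (Z)-2-methylbut-2-ene-1,4-diol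
Product: 15 (Z)-4-hydroxy-3-methylbut-2-en-1-yl acetate
Conditions: porcine pancreatic lipase, vinyl acetate, THF, rt
Reagents that add atoms: vinyl acetate C=COC(C)=O
Why: Lipase-catalysed transesterification with an enol ester acylates the less hindered primary hydroxyl (on the CH2 next to the unsubstituted alkene carbon, the future C7), a known regioselective enzymatic mono-acylation of 2-substituted Z-but-2-ene-1,4-diols.

Step 7
Reactants: 15 (Z)-4-hydroxy-3-methylbut-2-en-1-yl acetate
Product: 16 (Z)-4-bromo-3-methylbut-2-en-1-yl acetate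
Conditions: CBr4, PPh3, CH2Cl2, 0 °C
Reagents that add atoms: carbon tetrabromide BrC(Br)(Br)Br
Why: Appel bromination converts the primary allylic alcohol into the bromide by direct SN2 displacement under neutral conditions, so the Z geometry and the acetate should be preserved.

Step 8
Reactants: 12 (R)-4-benzyl-3-[(E)-7-methoxy-4-methyl-7-oxohept-3-enoyl]oxazolidin-2-one; 16 (Z)-4-bromo-3-methylbut-2-en-1-yl acetate
Product: 18 (R)-4-benzyl-3-[(2R,3E)-2-[(Z)-4-acetoxy-2-methylbut-2-en-1-yl]-7-methoxy-4-methyl-7-oxohept-3-enoyl]oxazolidin-2-one, via sodium dienolate 17 (not isolated)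
Conditions: NaHMDS, THF, −78 °C; then 16, −78 to −45 °C
Reagents that add atoms: none
Why: Oxazolidinone-controlled (Evans) alkylation, in which the chelated Z sodium dienolate reacts at its α-carbon with the allylic bromide on the face opposite the benzyl group, which with the R auxiliary should set C1 as R, while the E alkene makes Dieckmann closure onto the chain ester geometrically impossible.

Step 9
Reactants: 18 alkylated imide
Product: 19 S-ethyl (2R,3E)-2-[(Z)-4-acetoxy-2-methylbut-2-en-1-yl]-7-methoxy-4-methyl-7-oxohept-3-enethioate
Conditions: EtSH, n-BuLi, THF, 0 °C; aqueous NH4Cl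
Reagents that add atoms: ethanethiol CCS (used as lithium ethanethiolate [Li+].CC[S-])
Why: Thiolate cleavage of the exocyclic imide carbonyl (acyl transfer to sulfur) uses a weakly basic nucleophile at 0 °C, so the epimerisable α-vinyl C1 centre, the acetate and the methyl ester should survive while the auxiliary is released.

Step 10
Reactants: 19 S-ethyl thioester diene
Product: 22 methyl 3-[(1R,2R,5S)-2-(acetoxymethyl)-5-[(ethylsulfanyl)carbonyl]-1,3-dimethylcyclohex-3-en-1-yl]propanoate, via C5 carbocation 20 (not isolated), via C3 carbocation 21 (not isolated)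
Conditions: FSO3H (5 equiv), 2-nitropropane, −78 °C; then Et3N, aqueous NaHCO3
Reagents that add atoms: none
Why: Proposed new method: Markovnikov protonation of the E C5=C6 alkene gives the tertiary C5 cation, reversibly held by the neighbouring ester and thioester carbonyl oxygens, and C4 of the Z C3=C4 alkene captures it to form the C4–C5 bond, after which the tertiary C3 cation loses a C2 proton to give the C2=C3 alkene; the closest known reaction type is the superacid-promoted cyclisation of neryl and geranyl acetates or geranic esters to α-cyclogeranyl derivatives. The single ring closes in a 6-endo-trig mode through a chair in which the C1 thioester is equatorial. C4 is set by the Z alkene, which places C7 axial and hence cis to the C1 substituent, and C5 is set by the E alkene, which places its methyl axial and the chain equatorial, the absolute sense of both following from the existing C1 centre because the other chair would put the C1 group 1,3-diaxial to the C5 methyl. The step needs site-selective protonation of C5=C6 (secured by the deactivating allylic acetate on C3=C4), kinetic proton loss from C2 at −78 °C, and transfer of the C5=C6 geometry, which has not been shown for a protonated alkene carrying two different alkyl groups and holds only if C–C bond formation keeps pace with protonation; otherwise the C5 configuration rests only on the modest preference of the larger chain for the equatorial site.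

Step 11
Reactants: 22 cyclohexene thioester
Product: 23 methyl 3-[(1R,2R,5S)-2-(acetoxymethyl)-5-acetyl-1,3-dimethylcyclohex-3-en-1-yl]propanoate
Conditions: CuI, MeLi, Et2O, 0 °C (gives Me2CuLi); then 22, −78 °C; aqueous NH4Cl
Reagents that add atoms: methyllithium C[Li] (used as lithium dimethylcuprate [Li+].C[Cu-]C)
Why: Ketone synthesis from a thioester and a lithium dialkylcuprate (acyl substitution) is selective for the thioester over the methyl ester and the acetate at −78 °C and creates no stereocentre.

Step 12
Reactants: 23 methyl ketone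
Product: 24 methyl 3-[(1R,2R,5S)-2-(acetoxymethyl)-1,3-dimethyl-5-(prop-1-en-2-yl)cyclohex-3-en-1-yl]propanoate
Conditions: Zn, CH2Br2, TiCl4, THF, 0 °C (pre-formed reagent); then 23, CH2Cl2, rt
Reagents that add atoms: dibromomethane BrCBr
Why: Takai–Lombardo methylenation with the Zn/CH2Br2/TiCl4 reagent is non-basic, so the epimerisable β,γ-unsaturated methyl ketone should become the isopropenyl group without touching the esters or moving the ring alkene.

Step 13
Reactants: 24 isopropenyl acetate
Product: 25 methyl 3-[(1R,2R,5S)-2-(hydroxymethyl)-1,3-dimethyl-5-(prop-1-en-2-yl)cyclohex-3-en-1-yl]propanoate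
Conditions: K2CO3, MeOH, rt
Reagents that add atoms: none
Why: Base-catalysed transesterification (methanolysis) removes the primary acetate while the methyl ester is only exchanged degenerately.

Step 14
Reactants: 25 primary alcohol; 26 umbelliferone
Product: 27 methyl 3-[(1R,2R,5S)-1,3-dimethyl-2-{[(2-oxo-2H-chromen-7-yl)oxy]methyl}-5-(prop-1-en-2-yl)cyclohex-3-en-1-yl]propanoate
Conditions: PPh3, DIAD, THF, 0 °C to rt
Reagents that add atoms: none
Why: Mitsunobu etherification of the primary C7 alcohol with the acidic phenol of umbelliferone forms the aryl ether under neutral conditions at a carbon that is not a stereocentre.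

Step 15
Reactants: 27 coumarin ether methyl ester
Product: 29 CNP0301632.1 (target acid), via trilithium coumarinate 28 (not isolated)
Conditions: LiOH (excess), THF/H2O, rt, dark; then 1 M HCl to pH 2, 0 °C to rt
Reagents that add atoms: lithium hydroxide [Li+].[OH-]
Why: Saponification of the methyl ester with excess hydroxide also opens the coumarin lactone to the Z-coumarinate, which re-closes spontaneously on acidification, so the free acid should be obtained with the coumarin and both alkenes intact.

**Compound list**

1 | tert-butyl acetate | CC(=O)OC(C)(C)C | starting material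
2 | methacrolein | C=C(C)C=O | starting material
3 | lithium enolate of tert-butyl acetate | C=C([O-])OC(C)(C)C.[Li+] | intermediate
4 | tert-butyl 3-hydroxy-4-methylpent-4-enoate (racemic) | C=C(C)C(O)CC(=O)OC(C)(C)C | intermediate
5 | trimethyl orthoacetate | CC(OC)(OC)OC | starting material
6 | mixed ketene acetal of 4 (methyl 1-(tert-butoxycarbonylmethyl)-2-methylallyl ketene acetal) | C=C(OC)OC(CC(=O)OC(C)(C)C)C(C)=C | intermediate
7 | 1-tert-butyl 7-methyl (E)-4-methylhept-3-enedioate | COC(=O)CC/C(C)=C/CC(=O)OC(C)(C)C | intermediate
8 | trimethylsilyl ester of 9 | COC(=O)CC/C(C)=C/CC(=O)O[Si](C)(C)C | intermediate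
9 | (E)-7-methoxy-4-methyl-7-oxohept-3-enoic acid | COC(=O)CC/C(C)=C/CC(=O)O | intermediate
10 | (R)-4-benzyloxazolidin-2-one | O=C1N[C@H](Cc2ccccc2)CO1 | starting material
11 | mixed pivalic anhydride of 9 | COC(=O)CC/C(C)=C/CC(=O)OC(=O)C(C)(C)C | intermediate
12 | (R)-4-benzyl-3-[(E)-7-methoxy-4-methyl-7-oxohept-3-enoyl]oxazolidin-2-one | O=C1OC[C@@H](Cc2ccccc2)N1C(=O)C/C=C(\C)CCC(=O)OC | intermediate
13 | citraconic anhydride | CC1=CC(=O)OC1=O | starting material
14 | (Z)-2-methylbut-2-ene-1,4-diol | OC/C=C(/C)CO | intermediate
15 | (Z)-4-hydroxy-3-methylbut-2-en-1-yl acetate | CC(=O)OC/C=C(/C)CO | intermediate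
16 | (Z)-4-bromo-3-methylbut-2-en-1-yl acetate | CC(=O)OC/C=C(/C)CBr | intermediate
17 | sodium Z-dienolate of 12 | O=C1OC[C@@H](Cc2ccccc2)N1/C([O-])=C/C=C(\C)CCC(=O)OC.[Na+] | intermediate
18 | (R)-4-benzyl-3-[(2R,3E)-2-[(Z)-4-acetoxy-2-methylbut-2-en-1-yl]-7-methoxy-4-methyl-7-oxohept-3-enoyl]oxazolidin-2-one | O=C1OC[C@@H](Cc2ccccc2)N1C(=O)[C@@H](/C=C(C)/CCC(=O)OC)C/C(C)=C\COC(C)=O | intermediate
19 | S-ethyl (2R,3E)-2-[(Z)-4-acetoxy-2-methylbut-2-en-1-yl]-7-methoxy-4-methyl-7-oxohept-3-enethioate (cyclisation precursor) | CCSC(=O)[C@@H](/C=C(C)/CCC(=O)OC)C/C(C)=C\COC(C)=O | intermediate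
20 | tertiary C5 carbocation from 19 | CCSC(=O)[C@@H](C[C+](C)CCC(=O)OC)C/C(C)=C\COC(C)=O | intermediate
21 | tertiary C3 cyclohexyl carbocation | CCSC(=O)[C@@H]1C[C+](C)[C@H](COC(C)=O)[C@](C)(CCC(=O)OC)C1 | intermediate
22 | methyl 3-[(1R,2R,5S)-2-(acetoxymethyl)-5-[(ethylsulfanyl)carbonyl]-1,3-dimethylcyclohex-3-en-1-yl]propanoate (cyclisation product) | CCSC(=O)[C@@H]1C=C(C)[C@H](COC(C)=O)[C@](C)(CCC(=O)OC)C1 | intermediate
23 | methyl 3-[(1R,2R,5S)-2-(acetoxymethyl)-5-acetyl-1,3-dimethylcyclohex-3-en-1-yl]propanoate | CC(=O)[C@@H]1C=C(C)[C@H](COC(C)=O)[C@](C)(CCC(=O)OC)C1 | intermediate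
24 | methyl 3-[(1R,2R,5S)-2-(acetoxymethyl)-1,3-dimethyl-5-(prop-1-en-2-yl)cyclohex-3-en-1-yl]propanoate | C=C(C)[C@@H]1C=C(C)[C@H](COC(C)=O)[C@](C)(CCC(=O)OC)C1 | intermediate
25 | methyl 3-[(1R,2R,5S)-2-(hydroxymethyl)-1,3-dimethyl-5-(prop-1-en-2-yl)cyclohex-3-en-1-yl]propanoate | C=C(C)[C@@H]1C=C(C)[C@H](CO)[C@](C)(CCC(=O)OC)C1 | intermediate
26 | umbelliferone (7-hydroxycoumarin) | O=c1ccc2ccc(O)cc2o1 | starting material
27 | methyl 3-[(1R,2R,5S)-1,3-dimethyl-2-{[(2-oxo-2H-chromen-7-yl)oxy]methyl}-5-(prop-1-en-2-yl)cyclohex-3-en-1-yl]propanoate | C=C(C)[C@@H]1C=C(C)[C@H](COc2ccc3ccc(=O)oc3c2)[C@](C)(CCC(=O)OC)C1 | intermediate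
28 | trilithium salt of the ring-opened Z-coumarinate of 29 | C=C(C)[C@@H]1C=C(C)[C@H](COc2ccc(/C=C\C(=O)[O-])c([O-])c2)[C@](C)(CCC(=O)[O-])C1.[Li+].[Li+].[Li+] | intermediate
29 | CNP0301632.1, 3-[(1R,2R,5S)-1,3-dimethyl-2-{[(2-oxo-2H-chromen-7-yl)oxy]methyl}-5-(prop-1-en-2-yl)cyclohex-3-en-1-yl]propanoic acid | C=C(C)[C@@H]1C=C(C)[C@H](COc2ccc3ccc(=O)oc3c2)[C@](C)(CCC(=O)O)C1 | target

**Step count**

Total step count: 15. Longest linear sequence: 12 steps (steps 1–4 and 8–15); steps 5–7 make the bromide separately.

**Steps most likely to fail**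

1. Step 10 (the proposed new method). Three processes may go wrong. The C5 cation may live long enough to lose the E geometry, giving low selectivity at C5. A carbonyl oxygen may capture the cation for good, giving a lactone on quench. The proton may be lost toward C4 or the methyl group instead of C2. The fallback uses known chemistry and a stereospecific electrophile in place of the proton. It sets out from imide 18, because the thioester would not tolerate thiophilic divalent mercury. Treatment with Hg(OTf)2·PhNMe2 in MeNO2 at −20 °C, then aqueous NaCl, should close the ring by anti addition across the E alkene and give the C6-chloromercurio cyclohexene imide F1. Radical demercuration with Bu3SnH in toluene should give the cyclohexene imide F2. Thiolysis with LiSEt as in step 9 brings the route back at 22.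

2. Step 8. The dienolate may react at its γ-carbon, may be acylated by the acetate of the bromide, or may give low facial selectivity, so that C1 is not set cleanly. The fallback sets C1 by an auxiliary-controlled aldol reaction and makes the C5=C6 alkene afterwards. It sets out from bromide 16 and enolate 3. Alkylation of 3 with 16 (THF/DMPU, −78 °C) should give tert-butyl (Z)-6-acetoxy-4-methylhex-4-enoate F3. Cleavage as in step 3 gives (Z)-6-acetoxy-4-methylhex-4-enoic acid F4. Acylation of 10 as in step 4 gives (R)-4-benzyl-3-[(Z)-6-acetoxy-4-methylhex-4-enoyl]oxazolidin-2-one F5. A boron-mediated syn-aldol reaction with methacrolein 2 (Bu2BOTf, iPr2NEt, CH2Cl2, −78 to 0 °C) should give the (2R,3R) syn-aldol imide F6. Johnson–Claisen rearrangement of F6 with 5 as in step 2 builds the E alkene and the ester chain and comes back at 18.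

3. Step 14. The bulky alkoxyphosphonium at the β-branched C7 may be displaced slowly, so that the betaine is consumed by elimination or by alkylation of the hydrazide. The fallback replaces the redox condensation by a Williamson ether synthesis with a small pre-formed leaving group. It sets out from alcohol 25. MsCl and Et3N in CH2Cl2 at 0 °C should give the C7 mesylate F7. Heating F7 with umbelliferone 26 and Cs2CO3 in DMF at 70 °C comes back at 27.

**Further compounds**

F1 | step 10 | C6-chloromercurio cyclohexene imide (HgCl on C6, trans to the C1 acyl group and cis to the C5 methyl) | O=C1OC[C@@H](Cc2ccccc2)N1C(=O)[C@@H]3C=C(C)[C@H](COC(C)=O)[C@](C)(CCC(=O)OC)[C@H]3[Hg]Cl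
F2 | step 10 | cyclohexene imide (N-acyl oxazolidinone analogue of 22) | O=C1OC[C@@H](Cc2ccccc2)N1C(=O)[C@@H]3C=C(C)[C@H](COC(C)=O)[C@](C)(CCC(=O)OC)C3
F3 | step 8 | tert-butyl (Z)-6-acetoxy-4-methylhex-4-enoate | CC(=O)OC/C=C(/C)CCC(=O)OC(C)(C)C
F4 | step 8 | (Z)-6-acetoxy-4-methylhex-4-enoic acid | CC(=O)OC/C=C(/C)CCC(=O)O
F5 | step 8 | (R)-4-benzyl-3-[(Z)-6-acetoxy-4-methylhex-4-enoyl]oxazolidin-2-one | O=C1OC[C@@H](Cc2ccccc2)N1C(=O)CC/C(C)=C\COC(C)=O
F6 | step 8 | (R)-4-benzyl-3-[(2R,3R)-2-[(Z)-4-acetoxy-2-methylbut-2-en-1-yl]-3-hydroxy-4-methylpent-4-enoyl]oxazolidin-2-one | O=C1OC[C@@H](Cc2ccccc2)N1C(=O)[C@@H]([C@@H](O)C(C)=C)C/C(C)=C\COC(C)=O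
F7 | step 14 | methyl 3-[(1R,2R,5S)-1,3-dimethyl-2-[(methylsulfonyloxy)methyl]-5-(prop-1-en-2-yl)cyclohex-3-en-1-yl]propanoate | C=C(C)[C@@H]1C=C(C)[C@H](COS(C)(=O)=O)[C@](C)(CCC(=O)OC)C1
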